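**Plan**
The target is a single saturated 29-membered lactone ring (ring O plus C1–C28, with C1 the carbonyl carbon and C28 the OCH2 carbon) and has no stereocentre.
Enabling feature: ring carbons C17–C20 are plain methylenes far from the ester, so they can be carried as a conjugated 1,3-diyne C17≡C18–C19≡C20 whose central bond joins two terminal alkynes.
Retrosynthetic cuts, in order: (a) the eight C–H bonds at C17–C20, back to the diyne; (b) ring bond C18–C19; (c) ester bond C1(=O)–O, leaving a C18 alkynoic acid and a C10 alkynol.
Forward: the chain is joined at the ester (step 1), the only ring arises by oxidative C18–C19 coupling (step 2), and hydrogenation saturates the diyne (step 3).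
Stereochemistry: none to set; every compound of the route is achiral.

Key step: step 2

Remark: 17-octadecynoic acid (1) and 9-decyn-1-ol (2) are both catalogue chemicals and are taken as purchased; the C1–C28 numbering of the lactone is used for all intermediates.

Step 1
Reactants: 1 17-octadecynoic acid; 2 9-decyn-1-ol
Product: 4 dec-9-yn-1-yl octadec-17-ynoate, via O-acylisourea 3 (not isolated)
Conditions: DCC (1.1 equiv), DMAP (0.1 equiv), CH2Cl2, 0 °C to rt
Reagents that add atoms: none
Why: Steglich esterification: DCC converts acid 1 into the O-acylisourea 3, DMAP passes the acyl group to the unhindered primary alcohol 2 faster than the O-to-N acyl shift can occur, the carbodiimide leaves as its urea without contributing an atom to 4, and the two terminal alkynes are spectators.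

Step 2
Reactants: 4 dec-9-yn-1-yl octadec-17-ynoate
Product: 5 octacosa-17,19-diyn-28-olide (1-oxacyclononacosa-18,20-diyn-2-one)
Conditions: Cu(OAc)2 (10 equiv), pyridine/Et2O 5:1, 45 °C, syringe-pump addition of 4 over 12 h (about 1 mM at the end), Ar
Reagents that add atoms: none
Why: Pyridine-assisted deprotonation turns each copper-bound C≡C–H terminus of 4 into a copper acetylide, two divalent-copper acetylide units meet in a dinuclear acetate-bridged complex, and bimetallic reductive elimination forms the C18–C19 sp–sp bond while both copper centres leave as monovalent CuOAc. The closest known reaction type is the Eglinton variant of the Glaser coupling, as applied to α,ω-diynes under high dilution to give macrocyclic 1,3-diynes. The single ring closes end to end, the chain termini C18 and C19 joining to give the 29-membered lactone, a ring large enough to hold the linear C17–C20 diyne rod without strain. No stereocentre is formed. The step needs ring closure to outrun intermolecular coupling to the 58-membered cyclic dimer and open oligomers, and this should be secured by feeding 4 slowly into a warm excess of Cu(OAc)2 so that its standing concentration stays very low. The ester is inert to Cu(OAc)2 in pyridine, and no alcohol cosolvent is present that could transesterify it.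

Step 3
Reactants: 5 octacosa-17,19-diyn-28-olide
Product: 6 octacosanolide
Conditions: H2 (1 atm), 10% Pd/C, EtOAc/THF 1:1, rt
Reagents that add atoms: none
Why: Heterogeneous catalytic hydrogenation over palladium on carbon should add four H2 across the conjugated diyne to give the saturated C17–C20 segment, while the lactone, which has no benzylic, allylic or propargylic C–O bond, is untouched and no stereocentre arises.

**Compound list**
1 | 17-octadecynoic acid (octadec-17-ynoic acid) | C#CCCCCCCCCCCCCCCCC(=O)O | starting material
2 | 9-decyn-1-ol (dec-9-yn-1-ol) | C#CCCCCCCCCO | starting material
3 | O-(octadec-17-ynoyl)-N,N'-dicyclohexylisourea (formed in the flask, not isolated) | C#CCCCCCCCCCCCCCCCC(=O)OC(=NC1CCCCC1)NC1CCCCC1 | intermediate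
4 | dec-9-yn-1-yl octadec-17-ynoate | C#CCCCCCCCCCCCCCCCC(=O)OCCCCCCCCC#C | intermediate
5 | octacosa-17,19-diyn-28-olide (1-oxacyclononacosa-18,20-diyn-2-one) | O=C1CCCCCCCCCCCCCCCC#CC#CCCCCCCCCO1 | intermediate
6 | octacosanolide (1-oxacyclononacosan-2-one) | O=C1CCCCCCCCCCCCCCCCCCCCCCCCCCCO1 | target

Total step count: 3
Longest linear sequence: 3 steps (1 or 2 → 4 → 5 → 6)

**Steps most likely to fail**

1. Step 2. Intermolecular oxidative coupling may outrun ring closure, so that material drains into the cyclic dimer and open-chain oligomers however slowly 4 is fed. The fallback keeps the C18–C19 alkyne–alkyne bond but forms it between two separate molecules and closes the ring at the ester instead. It sets out from 2: bromination of the terminal alkyne (NBS, AgNO3 cat., acetone, rt) should give 10-bromodec-9-yn-1-ol F1. Cadiot–Chodkiewicz cross-coupling of the bromoalkyne with the terminal alkyne of acid 1 (CuCl cat., NH2OH·HCl, aqueous n-BuNH2, MeOH/THF, 0 °C) should then give 28-hydroxyoctacosa-17,19-diynoic acid F2. Shiina macrolactonization (2-methyl-6-nitrobenzoic anhydride, DMAP, Et3N, CH2Cl2, rt, slow addition) would pass through 28-hydroxyoctacosa-17,19-diynoic 2-methyl-6-nitrobenzoic anhydride F3, which is not isolated, and close the 29-membered lactone. Acyl-transfer lactonization of this kind is dependable at this ring size. The fallback comes back to the route at 5.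

2. Step 3. Hydrogen uptake may stall at the enyne or diene stage if traces of copper or pyridine carried over from step 2 poison the palladium surface, or if the increasingly waxy material falls out of solution onto the catalyst. The fallback replaces surface catalysis by a stoichiometric, metal-free hydrogen transfer. Diimide generated in the flask (TsNHNH2 in large excess, NaOAc, DME/H2O, reflux) should deliver hydrogen to the nonpolar C–C multiple bonds by concerted syn transfer and leave the lactone alone. It sets out from 5 and comes back at 6; no compound outside the list is made, entry F0.

3. Step 1. The activated acid may rearrange by O-to-N acyl shift to an unreactive N-acylurea, and the urea by-product may follow the waxy ester through chromatography. The fallback reverses the roles of the partners, forming the O–C28 bond by SN2 displacement instead of the C1–O bond by acyl transfer. It sets out from 2: mesylation (MsCl, Et3N, CH2Cl2, 0 °C) should give dec-9-yn-1-yl methanesulfonate F4, and O-alkylation of the cesium carboxylate of 1 with this mesylate (Cs2CO3, DMF, 50 °C) should give the ester, coming back to the route at 4.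

**Further compounds**
F1 | step 2 | 10-bromodec-9-yn-1-ol | OCCCCCCCCC#CBr
F2 | step 2 | 28-hydroxyoctacosa-17,19-diynoic acid | OC(=O)CCCCCCCCCCCCCCCC#CC#CCCCCCCCCO
F3 | step 2 | 28-hydroxyoctacosa-17,19-diynoic 2-methyl-6-nitrobenzoic anhydride (not isolated) | Cc1cccc([N+](=O)[O-])c1C(=O)OC(=O)CCCCCCCCCCCCCCCC#CC#CCCCCCCCCO
F0 | step 3 | none | none
F4 | step 1 | dec-9-yn-1-yl methanesulfonate | C#CCCCCCCCCOS(C)(=O)=O
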